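**Plan**

1. Numbering: chain atoms C1 (alkyne CH) to C15 (methyl). The oxolane ring is O6–C6–C7–C8–C9 and the oxepane ring is O7–C7–C8–C9–C10–C11–C12.
2. Retrosynthetic cuts, in order: C3=C4 (Peterson olefination of a C4 aldehyde); O6–C9 together with C10–Br (bromoetherification); C13–Br (SN2 on a carbinol); C9=C10 (ring-closing metathesis); C11–C12 (Evans glycolate allylation); O7–CH2 (Williamson ether) and C7–C8 (allylboration).
3. Forward order: a bis-homoallylic ether is built on (R)-butane-1,2,4-triol, closed first to the seven-membered oxepene, then bridged to the oxolane in the key step; the enyne is joined last.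
4. Stereochemistry: C6 comes from the triol, whose O-1, O-2 and O-4 become the oxepane oxygen, the oxolane oxygen and the aldehyde oxygen used for the enyne. C7 comes from a reagent-controlled allylboration, C12 from the Evans auxiliary, C13 from a Felkin–Anh reduction followed by inversion, and C9 and C10 from the key step.
5. Enabling feature: in the oxepene the hydroxyl on exocyclic C6 (attached to ring carbon C7) lies 1,3 to C9 of the cis C9=C10 ring alkene. O6 can reach C9 only across the ring face that carries the C7 side chain, so 5-exo opening of a bromonium ion gives the oxolane bridged over the oxepane (2,7-dioxabicyclo[4.2.1]nonane) with bromine anti on C10. A benzylidene 1,3-dioxane is the temporary ring that masks O6 and O4 until then.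

Key step: step 13

Remark: compounds 1, 5, 10 and 31 are taken as purchasable; 5 is the allylborane derived from (−)-α-pinene.

**Step 1**
Reactants: 1 (R)-butane-1,2,4-triol; 2 benzaldehyde dimethyl acetal
Product: 3 [(2R,4R)-2-phenyl-1,3-dioxan-4-yl]methanol
Conditions: PhCH(OMe)2, camphorsulfonic acid (cat.), CH2Cl2, rt
Reagents that add atoms: benzaldehyde dimethyl acetal, COC(OC)c1ccccc1
Why: Acid-catalysed transacetalisation under thermodynamic control should give the six-membered 1,3-dioxane with phenyl and hydroxymethyl both equatorial (cis), which sets the acetal carbon as R and leaves only the C1 hydroxyl free.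

**Step 2**
Reactants: 3 [(2R,4R)-2-phenyl-1,3-dioxan-4-yl]methanol
Product: 4 (2R,4R)-2-phenyl-1,3-dioxane-4-carbaldehyde
Conditions: Dess–Martin periodinane, NaHCO3, CH2Cl2, 0 °C to rt
Reagents that add atoms: none
Why: Buffered Dess–Martin oxidation of the primary alcohol is mild enough that the α-alkoxy aldehyde should form without epimerisation or acetal loss.

**Step 3**
Reactants: 4 (2R,4R)-2-phenyl-1,3-dioxane-4-carbaldehyde; 5 (+)-B-allyldiisopinocampheylborane
Product: 7 (1R)-1-[(2R,4R)-2-phenyl-1,3-dioxan-4-yl]but-3-en-1-ol, via borinate ester 6 (not isolated)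
Conditions: 5 (pentane solution), Et2O, −78 °C; then NaOH, H2O2, H2O, 0 °C to rt
Reagents that add atoms: (+)-B-allyldiisopinocampheylborane, C=CCB([C@H]1C[C@H]2C[C@@H]([C@@H]1C)C2(C)C)[C@H]1C[C@H]2C[C@@H]([C@@H]1C)C2(C)C
Why: Brown allylboration through a closed chair transition state, in which the (−)-α-pinene-derived reagent delivers allyl to the Re face of the aldehyde, should override the modest Felkin bias and set the carbinol as R, syn to the dioxane oxygen.

**Step 4**
Reactants: 7 (1R)-1-[(2R,4R)-2-phenyl-1,3-dioxan-4-yl]but-3-en-1-ol; 8 bromoacetic acid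
Product: 9 2-{[(1R)-1-[(2R,4R)-2-phenyl-1,3-dioxan-4-yl]but-3-en-1-yl]oxy}acetic acid
Conditions: NaH (excess), THF/DMF, 0 °C to rt; cold dilute HCl work-up
Reagents that add atoms: bromoacetic acid, OC(=O)CBr
Why: Williamson etherification of the sodium alkoxide with sodium bromoacetate should give the glycolic acid ether without touching a stereocentre.

**Step 5**
Reactants: 9 2-{[(1R)-1-[(2R,4R)-2-phenyl-1,3-dioxan-4-yl]but-3-en-1-yl]oxy}acetic acid; 10 (4S)-4-benzyl-1,3-oxazolidin-2-one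
Product: 12 (4S)-4-benzyl-3-(2-{[(1R)-1-[(2R,4R)-2-phenyl-1,3-dioxan-4-yl]but-3-en-1-yl]oxy}acetyl)-1,3-oxazolidin-2-one, via mixed pivalic anhydride 11 (not isolated)
Conditions: pivaloyl chloride, Et3N, THF, −78 to 0 °C; then 10 lithiated with n-BuLi, THF, −78 to 0 °C
Reagents that add atoms: (4S)-4-benzyl-1,3-oxazolidin-2-one, O=C1N[C@@H](Cc2ccccc2)CO1
Why: N-acylation of the lithiated oxazolidinone by the mixed anhydride should take place at the unhindered glycolyl carbonyl and install the Evans auxiliary.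

**Step 6**
Reactants: 12 (4S)-4-benzyl-3-(2-{[(1R)-1-[(2R,4R)-2-phenyl-1,3-dioxan-4-yl]but-3-en-1-yl]oxy}acetyl)-1,3-oxazolidin-2-one; 13 allyl iodide
Product: 15 (4S)-4-benzyl-3-[(2R)-2-{[(1R)-1-[(2R,4R)-2-phenyl-1,3-dioxan-4-yl]but-3-en-1-yl]oxy}pent-4-enoyl]-1,3-oxazolidin-2-one, via sodium enolate 14 (not isolated)
Conditions: NaN(SiMe3)2, THF, −78 °C; allyl iodide, −78 to −45 °C
Reagents that add atoms: allyl iodide, C=CCI
Why: Evans asymmetric alkylation, in which the chelated Z sodium enolate is shielded on one face by the benzyl group of the auxiliary, should add allyl anti to it and set the new ether-bearing carbon as R whatever the resident stereocentres.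

**Step 7**
Reactants: 15 (4S)-4-benzyl-3-[(2R)-2-{[(1R)-1-[(2R,4R)-2-phenyl-1,3-dioxan-4-yl]but-3-en-1-yl]oxy}pent-4-enoyl]-1,3-oxazolidin-2-one
Product: 16 (4S)-4-benzyl-3-{[(2R,7R)-7-[(2R,4R)-2-phenyl-1,3-dioxan-4-yl]-2,3,6,7-tetrahydrooxepin-2-yl]carbonyl}-1,3-oxazolidin-2-one
Conditions: second-generation Grubbs catalyst RuCl2(=CHPh)(H2IMes)(PCy3) (cat.), CH2Cl2 (dilute), 40 °C
Reagents that add atoms: none
Why: Ring-closing metathesis of the two terminal alkenes, helped by the gauche preference of the two C–O bonds of the α,α'-disubstituted ether, should close the seven-membered ring with a cis ring alkene and loss of ethylene.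

**Step 8**
Reactants: 16 (4S)-4-benzyl-3-{[(2R,7R)-7-[(2R,4R)-2-phenyl-1,3-dioxan-4-yl]-2,3,6,7-tetrahydrooxepin-2-yl]carbonyl}-1,3-oxazolidin-2-one; 17 N,O-dimethylhydroxylamine hydrochloride
Product: 18 (2R,7R)-N-methoxy-N-methyl-7-[(2R,4R)-2-phenyl-1,3-dioxan-4-yl]-2,3,6,7-tetrahydrooxepine-2-carboxamide
Conditions: MeNHOMe·HCl, AlMe3, CH2Cl2, −20 °C to rt
Reagents that add atoms: N,O-dimethylhydroxylamine hydrochloride, CNOC.Cl
Why: Aluminium amide transamination should cleave the exocyclic imide carbonyl, release the auxiliary and give the Weinreb amide without epimerising the α-alkoxy centre.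

**Step 9**
Reactants: 18 (2R,7R)-N-methoxy-N-methyl-7-[(2R,4R)-2-phenyl-1,3-dioxan-4-yl]-2,3,6,7-tetrahydrooxepine-2-carboxamide; 19 ethylmagnesium bromide
Product: 21 1-[(2R,7R)-7-[(2R,4R)-2-phenyl-1,3-dioxan-4-yl]-2,3,6,7-tetrahydrooxepin-2-yl]propan-1-one, via magnesium hemiaminal chelate 20 (not isolated)
Conditions: EtMgBr, THF, 0 °C; aqueous NH4Cl
Reagents that add atoms: ethylmagnesium bromide, CC[Mg]Br
Why: Weinreb ketone synthesis, in which the stable magnesium chelate stops the addition after one ethyl group and releases the ketone only on work-up.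

**Step 10**
Reactants: 21 1-[(2R,7R)-7-[(2R,4R)-2-phenyl-1,3-dioxan-4-yl]-2,3,6,7-tetrahydrooxepin-2-yl]propan-1-one
Product: 22 (1R)-1-[(2R,7R)-7-[(2R,4R)-2-phenyl-1,3-dioxan-4-yl]-2,3,6,7-tetrahydrooxepin-2-yl]propan-1-ol
Conditions: LiBH(s-Bu)3 (L-Selectride), THF, −78 °C; then NaOH, H2O2
Reagents that add atoms: none
Why: Felkin–Anh reduction, in which the bulky hydride attacks the ketone anti to the polar C–O bond of the ring oxygen, should give the (1R) alcohol syn to that oxygen.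

**Step 11**
Reactants: 22 (1R)-1-[(2R,7R)-7-[(2R,4R)-2-phenyl-1,3-dioxan-4-yl]-2,3,6,7-tetrahydrooxepin-2-yl]propan-1-ol; 23 carbon tetrabromide
Product: 25 (2R,4R)-4-[(2R,7R)-7-[(1S)-1-bromopropyl]-2,3,6,7-tetrahydrooxepin-2-yl]-2-phenyl-1,3-dioxane, via alkoxyphosphonium bromide 24 (not isolated)
Conditions: CBr4, P(n-C8H17)3, toluene, 70 °C
Reagents that add atoms: carbon tetrabromide, BrC(Br)(Br)Br
Why: Appel-type bromination, in which bromide displaces the alkoxyphosphonium group in an SN2 step with inversion, should convert the (1R) alcohol into the (1S) bromide.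

**Step 12**
Reactants: 25 (2R,4R)-4-[(2R,7R)-7-[(1S)-1-bromopropyl]-2,3,6,7-tetrahydrooxepin-2-yl]-2-phenyl-1,3-dioxane
Product: 26 (3R)-3-[(2R,7R)-7-[(1S)-1-bromopropyl]-2,3,6,7-tetrahydrooxepin-2-yl]propane-1,3-diol
Conditions: AcOH/THF/H2O, 45 °C
Reagents that add atoms: none
Why: Mild aqueous acid should hydrolyse the benzylidene acetal, freeing the secondary hydroxyl needed as nucleophile and the primary hydroxyl needed later, while the alkene and the secondary bromide stay inert.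

**Step 13**
Reactants: 26 (3R)-3-[(2R,7R)-7-[(1S)-1-bromopropyl]-2,3,6,7-tetrahydrooxepin-2-yl]propane-1,3-diol; 27 N-bromosuccinimide
Product: 29 2-[(1R,3R,5R,6R,8R)-5-bromo-3-[(1S)-1-bromopropyl]-2,7-dioxabicyclo[4.2.1]nonan-8-yl]ethan-1-ol, via bromonium ion 28 (not isolated)
Conditions: NBS, MeCN, 0 °C, dark
Reagents that add atoms: N-bromosuccinimide, O=C1CCC(=O)N1Br
Why: NBS transfers Br+ reversibly to both faces of the ring C9=C10 alkene, but only the bromonium ion on the face opposite the C7 side chain can be opened, by backside attack of the C6 hydroxyl at C9, after which succinimide takes up the proton. The closest known reaction type is the intramolecular bromoetherification of a γ,δ-unsaturated alcohol, the laboratory counterpart of the haloperoxidase step by which such bromo ethers are thought to arise in the alga. The one ring formed, the oxolane O6–C6–C7–C8–C9, closes in the 5-exo mode and thereby bridges the oxepane to the 2,7-dioxabicyclo[4.2.1]nonane. C9 is controlled by the C7 stereocentre, because the two-atom O6–C6 bridge can only span C7 and C9 on the same ring face, and C10 by the anti opening of the bromonium ion of the cis alkene, which puts bromine trans to the new C–O bond. The step needs regioselectivity for C9 over C10 (6-endo, leading to a more strained bicyclo[3.2.2] skeleton) and for the secondary over the primary hydroxyl (seven-membered closure), both secured by the 5-exo geometry, and it needs the absence of a second nucleophile and a second alkene, secured by having C13 already as the bromide and by postponing the enyne.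

**Step 14**
Reactants: 29 2-[(1R,3R,5R,6R,8R)-5-bromo-3-[(1S)-1-bromopropyl]-2,7-dioxabicyclo[4.2.1]nonan-8-yl]ethan-1-ol
Product: 30 2-[(1R,3R,5R,6R,8R)-5-bromo-3-[(1S)-1-bromopropyl]-2,7-dioxabicyclo[4.2.1]nonan-8-yl]acetaldehyde
Conditions: Dess–Martin periodinane, NaHCO3, CH2Cl2, 0 °C to rt
Reagents that add atoms: none
Why: Buffered Dess–Martin oxidation should give the β-alkoxy aldehyde without β-elimination of the oxolane oxygen or loss of the secondary bromides.

**Step 15**
Reactants: 30 2-[(1R,3R,5R,6R,8R)-5-bromo-3-[(1S)-1-bromopropyl]-2,7-dioxabicyclo[4.2.1]nonan-8-yl]acetaldehyde; 31 1,3-bis(triisopropylsilyl)propyne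
Product: 33 {(3Z)-5-[(1R,3R,5R,6R,8R)-5-bromo-3-[(1S)-1-bromopropyl]-2,7-dioxabicyclo[4.2.1]nonan-8-yl]pent-3-en-1-yn-1-yl}tri(propan-2-yl)silane, via lithium β-silyl alkoxide 32 (not isolated)
Conditions: 31, n-BuLi, THF, −78 °C; then 30, −78 to 0 °C
Reagents that add atoms: 1,3-bis(triisopropylsilyl)propyne, CC(C)[Si](C(C)C)(C(C)C)CC#C[Si](C(C)C)(C(C)C)C(C)C
Why: Peterson olefination, in which the lithiated bis-silyl propyne adds to the aldehyde and the β-silyl alkoxide loses lithium triisopropylsilanolate by syn elimination, should give the Z enyne because the bulky silyl groups favour the adduct that leads to it.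

**Step 16**
Reactants: 33 {(3Z)-5-[(1R,3R,5R,6R,8R)-5-bromo-3-[(1S)-1-bromopropyl]-2,7-dioxabicyclo[4.2.1]nonan-8-yl]pent-3-en-1-yn-1-yl}tri(propan-2-yl)silane
Product: 34 (1R,3R,5R,6R,8R)-5-bromo-3-[(1S)-1-bromopropyl]-8-[(2Z)-pent-2-en-4-yn-1-yl]-2,7-dioxabicyclo[4.2.1]nonane
Conditions: Bu4NF, THF, −20 to 0 °C
Reagents that add atoms: none
Why: Fluoride-induced protodesilylation of the alkynylsilane at low temperature should free the terminal alkyne and leave the secondary bromides and the Z alkene untouched.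

**Compound list**

1 | (R)-butane-1,2,4-triol | OCC[C@@H](O)CO | starting material
2 | benzaldehyde dimethyl acetal | COC(OC)c1ccccc1 | starting material
3 | [(2R,4R)-2-phenyl-1,3-dioxan-4-yl]methanol | OC[C@H]1CCO[C@@H](c2ccccc2)O1 | intermediate
4 | (2R,4R)-2-phenyl-1,3-dioxane-4-carbaldehyde | O=C[C@H]1CCO[C@@H](c2ccccc2)O1 | intermediate
5 | (+)-B-allyldiisopinocampheylborane, from (−)-α-pinene | C=CCB([C@H]1C[C@H]2C[C@@H]([C@@H]1C)C2(C)C)[C@H]1C[C@H]2C[C@@H]([C@@H]1C)C2(C)C | starting material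
6 | borinate ester of 7 (O-bound diisopinocampheylboryl) | C=CC[C@@H](OB([C@H]1C[C@H]2C[C@@H]([C@@H]1C)C2(C)C)[C@H]3C[C@H]4C[C@@H]([C@@H]3C)C4(C)C)[C@H]5CCO[C@@H](c6ccccc6)O5 | intermediate
7 | (1R)-1-[(2R,4R)-2-phenyl-1,3-dioxan-4-yl]but-3-en-1-ol | C=CC[C@@H](O)[C@H]1CCO[C@@H](c2ccccc2)O1 | intermediate
8 | bromoacetic acid | OC(=O)CBr | starting material
9 | 2-{[(1R)-1-[(2R,4R)-2-phenyl-1,3-dioxan-4-yl]but-3-en-1-yl]oxy}acetic acid | C=CC[C@@H](OCC(=O)O)[C@H]1CCO[C@@H](c2ccccc2)O1 | intermediate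
10 | (4S)-4-benzyl-1,3-oxazolidin-2-one | O=C1N[C@@H](Cc2ccccc2)CO1 | starting material
11 | mixed anhydride of 9 with pivalic acid | C=CC[C@@H](OCC(=O)OC(=O)C(C)(C)C)[C@H]1CCO[C@@H](c2ccccc2)O1 | intermediate
12 | (4S)-4-benzyl-3-(2-{[(1R)-1-[(2R,4R)-2-phenyl-1,3-dioxan-4-yl]but-3-en-1-yl]oxy}acetyl)-1,3-oxazolidin-2-one | C=CC[C@@H](OCC(=O)N1[C@@H](Cc2ccccc2)COC1=O)[C@H]3CCO[C@@H](c4ccccc4)O3 | intermediate
13 | allyl iodide | C=CCI | starting material
14 | Z sodium enolate of 12 | C=CC[C@@H](O/C=C(\[O-])N1[C@@H](Cc2ccccc2)COC1=O)[C@H]3CCO[C@@H](c4ccccc4)O3.[Na+] | intermediate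
15 | (4S)-4-benzyl-3-[(2R)-2-{[(1R)-1-[(2R,4R)-2-phenyl-1,3-dioxan-4-yl]but-3-en-1-yl]oxy}pent-4-enoyl]-1,3-oxazolidin-2-one | C=CC[C@@H](O[C@H](CC=C)C(=O)N1[C@@H](Cc2ccccc2)COC1=O)[C@H]3CCO[C@@H](c4ccccc4)O3 | intermediate
16 | (4S)-4-benzyl-3-{[(2R,7R)-7-[(2R,4R)-2-phenyl-1,3-dioxan-4-yl]-2,3,6,7-tetrahydrooxepin-2-yl]carbonyl}-1,3-oxazolidin-2-one | O=C(N1[C@@H](Cc2ccccc2)COC1=O)[C@H]3C/C=C\C[C@@H](O3)[C@H]4CCO[C@@H](c5ccccc5)O4 | intermediate
17 | N,O-dimethylhydroxylamine hydrochloride | CNOC.Cl | starting material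
18 | (2R,7R)-N-methoxy-N-methyl-7-[(2R,4R)-2-phenyl-1,3-dioxan-4-yl]-2,3,6,7-tetrahydrooxepine-2-carboxamide | CON(C)C(=O)[C@H]1C/C=C\C[C@@H](O1)[C@H]2CCO[C@@H](c3ccccc3)O2 | intermediate
19 | ethylmagnesium bromide | CC[Mg]Br | starting material
20 | bromomagnesium hemiaminal chelate from 18 and 19 (both configurations at the new carbon) | CCC(O[Mg]Br)(N(C)OC)[C@H]1C/C=C\C[C@@H](O1)[C@H]2CCO[C@@H](c3ccccc3)O2 | intermediate
21 | 1-[(2R,7R)-7-[(2R,4R)-2-phenyl-1,3-dioxan-4-yl]-2,3,6,7-tetrahydrooxepin-2-yl]propan-1-one | CCC(=O)[C@H]1C/C=C\C[C@@H](O1)[C@H]2CCO[C@@H](c3ccccc3)O2 | intermediate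
22 | (1R)-1-[(2R,7R)-7-[(2R,4R)-2-phenyl-1,3-dioxan-4-yl]-2,3,6,7-tetrahydrooxepin-2-yl]propan-1-ol | CC[C@@H](O)[C@H]1C/C=C\C[C@@H](O1)[C@H]2CCO[C@@H](c3ccccc3)O2 | intermediate
23 | carbon tetrabromide | BrC(Br)(Br)Br | starting material
24 | alkoxyphosphonium bromide of 22 | CC[C@@H](O[P+](CCCCCCCC)(CCCCCCCC)CCCCCCCC)[C@H]1C/C=C\C[C@@H](O1)[C@H]2CCO[C@@H](c3ccccc3)O2.[Br-] | intermediate
25 | (2R,4R)-4-[(2R,7R)-7-[(1S)-1-bromopropyl]-2,3,6,7-tetrahydrooxepin-2-yl]-2-phenyl-1,3-dioxane | CC[C@H](Br)[C@H]1C/C=C\C[C@@H](O1)[C@H]2CCO[C@@H](c3ccccc3)O2 | intermediate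
26 | (3R)-3-[(2R,7R)-7-[(1S)-1-bromopropyl]-2,3,6,7-tetrahydrooxepin-2-yl]propane-1,3-diol | OCC[C@@H](O)[C@H]1C/C=C\C[C@H]([C@@H](Br)CC)O1 | intermediate
27 | N-bromosuccinimide | O=C1CCC(=O)N1Br | starting material
28 | bromonium ion of 26 on the ring face opposite the C7 side chain, succinimide anion as counter-ion | OCC[C@@H](O)[C@H]1C[C@@H]2[Br+][C@@H]2C[C@H]([C@@H](Br)CC)O1.O=C1CCC(=O)[N-]1 | intermediate
29 | 2-[(1R,3R,5R,6R,8R)-5-bromo-3-[(1S)-1-bromopropyl]-2,7-dioxabicyclo[4.2.1]nonan-8-yl]ethan-1-ol | OCC[C@H]1O[C@@H]2C[C@H]1O[C@@H]([C@@H](Br)CC)C[C@H]2Br | intermediate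
30 | 2-[(1R,3R,5R,6R,8R)-5-bromo-3-[(1S)-1-bromopropyl]-2,7-dioxabicyclo[4.2.1]nonan-8-yl]acetaldehyde | O=CC[C@H]1O[C@@H]2C[C@H]1O[C@@H]([C@@H](Br)CC)C[C@H]2Br | intermediate
31 | 1,3-bis(triisopropylsilyl)propyne | CC(C)[Si](C(C)C)(C(C)C)CC#C[Si](C(C)C)(C(C)C)C(C)C | starting material
32 | lithium β-silyl alkoxide from 30 and lithiated 31 (3S,4R adduct drawn; its 3R,4S partner eliminates alike) | [Li+].[O-][C@H](C[C@H]1O[C@@H]2C[C@H]1O[C@@H]([C@@H](Br)CC)C[C@H]2Br)[C@H](C#C[Si](C(C)C)(C(C)C)C(C)C)[Si](C(C)C)(C(C)C)C(C)C | intermediate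
33 | {(3Z)-5-[(1R,3R,5R,6R,8R)-5-bromo-3-[(1S)-1-bromopropyl]-2,7-dioxabicyclo[4.2.1]nonan-8-yl]pent-3-en-1-yn-1-yl}tri(propan-2-yl)silane | CC(C)[Si](C(C)C)(C(C)C)C#C/C=C\C[C@H]1O[C@@H]2C[C@H]1O[C@@H]([C@@H](Br)CC)C[C@H]2Br | intermediate
34 | (1R,3R,5R,6R,8R)-5-bromo-3-[(1S)-1-bromopropyl]-8-[(2Z)-pent-2-en-4-yn-1-yl]-2,7-dioxabicyclo[4.2.1]nonane | C#C/C=C\C[C@H]1O[C@@H]2C[C@H]1O[C@@H]([C@@H](Br)CC)C[C@H]2Br | target

**Step count**

Total steps: 16. Longest linear sequence: 16 steps (from 1 to 34; the route is fully linear).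

**Steps most likely to fail**

1. Step 11 (bromination with inversion). What may go wrong: the oxepene oxygen may take part in the ionising alkoxyphosphonium ion, giving retention or ring rearrangement through an oxiranium ion, and E2 elimination may compete at 70 °C. The fallback sets out from 22 and replaces the one-pot phosphonium activation by an isolated sulfonate and a separate low-temperature SN2 step. Chloromethanesulfonyl chloride and 2,6-lutidine (CH2Cl2, 0 °C) should give (1R)-1-[(2R,7R)-7-[(2R,4R)-2-phenyl-1,3-dioxan-4-yl]-2,3,6,7-tetrahydrooxepin-2-yl]propyl chloromethanesulfonate F1. LiBr in THF at or below rt should then displace it with inversion, which comes back to the route at 25.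

2. Step 15 (Peterson olefination). What may go wrong: the organolithium may deprotonate the aldehyde at the α-carbon, followed by β-elimination of the oxolane oxygen (ring opening), or the Z selectivity of the elimination may erode. The fallback sets out from 30 and builds the enyne by cross-coupling instead. Stork–Zhao olefination (Ph3PCH2I iodide, NaN(SiMe3)2, THF, −78 °C) should give the Z vinyl iodide (1R,3R,5R,6R,8R)-5-bromo-3-[(1S)-1-bromopropyl]-8-[(2Z)-3-iodoprop-2-en-1-yl]-2,7-dioxabicyclo[4.2.1]nonane F2. Sonogashira coupling with ethynyltrimethylsilane (Pd(PPh3)4, CuI, i-Pr2NH) should give {(3Z)-5-[(1R,3R,5R,6R,8R)-5-bromo-3-[(1S)-1-bromopropyl]-2,7-dioxabicyclo[4.2.1]nonan-8-yl]pent-3-en-1-yn-1-yl}trimethylsilane F3. K2CO3 in MeOH then removes the silyl group and comes back to the route at 34, so steps 15 and 16 are both replaced.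

3. Step 3 (allylboration). What may go wrong: facial selectivity may be poor, because the reagent has to overrule the Felkin preference of the α-alkoxy aldehyde (mismatched pairing). The fallback sets out from 4 and uses substrate control followed by inversion. Zinc-mediated Barbier allylation (allyl bromide, Zn, THF/aqueous NH4Cl) should follow the Felkin sense to (1S)-1-[(2R,4R)-2-phenyl-1,3-dioxan-4-yl]but-3-en-1-ol F4. Mitsunobu inversion (4-nitrobenzoic acid, PPh3, diisopropyl azodicarboxylate) should give (1R)-1-[(2R,4R)-2-phenyl-1,3-dioxan-4-yl]but-3-en-1-yl 4-nitrobenzoate F5, and K2CO3 in MeOH comes back to the route at 7. The same two steps would recycle any (1S) epimer formed in step 3.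

**Further compounds**

F1 | step 11 | (1R)-1-[(2R,7R)-7-[(2R,4R)-2-phenyl-1,3-dioxan-4-yl]-2,3,6,7-tetrahydrooxepin-2-yl]propyl chloromethanesulfonate | CC[C@@H](OS(=O)(=O)CCl)[C@H]1C/C=C\C[C@@H](O1)[C@H]2CCO[C@@H](c3ccccc3)O2
F2 | step 15 | (1R,3R,5R,6R,8R)-5-bromo-3-[(1S)-1-bromopropyl]-8-[(2Z)-3-iodoprop-2-en-1-yl]-2,7-dioxabicyclo[4.2.1]nonane | I/C=C\C[C@H]1O[C@@H]2C[C@H]1O[C@@H]([C@@H](Br)CC)C[C@H]2Br
F3 | step 15 | {(3Z)-5-[(1R,3R,5R,6R,8R)-5-bromo-3-[(1S)-1-bromopropyl]-2,7-dioxabicyclo[4.2.1]nonan-8-yl]pent-3-en-1-yn-1-yl}trimethylsilane | C[Si](C)(C)C#C/C=C\C[C@H]1O[C@@H]2C[C@H]1O[C@@H]([C@@H](Br)CC)C[C@H]2Br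
F4 | step 3 | (1S)-1-[(2R,4R)-2-phenyl-1,3-dioxan-4-yl]but-3-en-1-ol | C=CC[C@H](O)[C@H]1CCO[C@@H](c2ccccc2)O1
F5 | step 3 | (1R)-1-[(2R,4R)-2-phenyl-1,3-dioxan-4-yl]but-3-en-1-yl 4-nitrobenzoate | C=CC[C@@H](OC(=O)c1ccc(cc1)[N+](=O)[O-])[C@H]2CCO[C@@H](c3ccccc3)O2
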